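## Retrosynthetic overview

- Maackin ⇐ hexa‑MOM ether ⇐ Heck coupling of a 6‑vinyl‑2,3‑diaryl‑1,4‑benzodioxane with 1‑bromo‑3,5‑bis(methoxymethoxy)benzene; the vinyl group comes from a formyl group (Wittig).
- C2–aryl (catechol ring) bond ⇐ visible‑light Ni/photoredox decarboxylative arylation of a 3‑aryl‑benzodioxane‑2‑carboxylic acid, set trans by C3.
- Benzodioxane ring ⇐ α‑OH SNAr onto 3‑bromo‑4‑fluorobenzaldehyde (fixes which oxygen is para to the formyl group), then intramolecular C–O coupling of the benzylic OH.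
- C3–aryl (resorcinol ring) bond ⇐ the same photochemical decarboxylative arylation on the D‑tartrate acetonide mono‑acid, set trans by the neighbouring tartrate centre.
- Ring order: dioxolane (bought) → 1,4‑dioxane ring (steps 6–7); all aromatic rings are bought. Both stereogenic C–O bonds are those of D‑tartaric acid.

Assumption: the target SMILES is read as the trans‑(2R,3R)‑benzodioxane with the catechol ring on the carbon whose oxygen is para to the styryl group; a one‑pot sequence is counted as one step.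

## Route

**Step 1**
Reactants: 1, 5‑bromobenzene‑1,3‑diol
Product: 2, 1‑bromo‑3,5‑bis(methoxymethoxy)benzene
Conditions: MOMCl, i‑Pr2NEt, CH2Cl2, 0 °C → rt
Reagents that add atoms: chloromethyl methyl ether, COCCl
Why: Phenol O‑alkylation (MOM acetal protection); MOM ethers tolerate the bases, Ni, Pd and light used later and are removed by acid at the end.

**Step 2**
Reactants: 3, 4‑bromobenzene‑1,2‑diol
Product: 4, 4‑bromo‑1,2‑bis(methoxymethoxy)benzene
Conditions: MOMCl, i‑Pr2NEt, CH2Cl2, 0 °C → rt
Reagents that add atoms: chloromethyl methyl ether, COCCl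
Why: Same MOM protection, giving the catechol aryl bromide for step 8.

**Step 3**
Reactants: 5, dimethyl (4S,5S)‑2,2‑dimethyl‑1,3‑dioxolane‑4,5‑dicarboxylate (acetonide dimethyl ester of D‑(−)‑tartaric acid)
Product: 6, (4S,5S)‑5‑(methoxycarbonyl)‑2,2‑dimethyl‑1,3‑dioxolane‑4‑carboxylic acid
Conditions: KOH (1.0 equiv), MeOH, 0 °C → rt; KHSO4 work‑up
Reagents that add atoms: potassium hydroxide (hydroxide O), [K+].[OH-]
Why: Mono‑saponification of a C2‑symmetric diester (the first carboxylate slows the second hydrolysis); no bond to a stereocentre is touched, so both centres stay (S).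

**Step 4**
Reactants: 6 (1.5 equiv); 2
Product: 7, methyl (4S,5R)‑5‑[3,5‑bis(methoxymethoxy)phenyl]‑2,2‑dimethyl‑1,3‑dioxolane‑4‑carboxylate (trans)
Conditions: 4CzIPN (2 mol%), NiCl2·glyme (10 mol%), dtbbpy (15 mol%), Cs2CO3, DMF, 450 nm LEDs, 25 °C, degassed
Reagents that add atoms: none
Why: Ni/photoredox decarboxylative arylation of an α‑oxy acid: photo‑oxidation of the carboxylate and loss of CO2 give a dioxolan‑4‑yl radical, and the Ni–aryl bond forms anti to the neighbouring CO2Me on the rigid five‑membered ring, so the new benzylic centre (5R) is dictated by the remaining tartrate centre (minor cis isomer removed by chromatography).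

**Step 5**
Reactants: 7
Product: 8, methyl (2S,3R)‑3‑[3,5‑bis(methoxymethoxy)phenyl]‑2,3‑dihydroxypropanoate
Conditions: AcOH/H2O (4:1), 50 °C
Reagents that add atoms: none (water supplies only H to the product)
Why: Acid‑catalysed ketal hydrolysis cleaves only at the acetal carbon, so C2 and C3 keep their configuration; the 3,5‑dioxygenated benzylic C–O does not ionise and aryl MOM ethers hydrolyse much more slowly than the ketal in aqueous acetic acid.

**Step 6**
Reactants: 8; 9, 3‑bromo‑4‑fluorobenzaldehyde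
Product: 10, methyl (2S,3R)‑2‑(2‑bromo‑4‑formylphenoxy)‑3‑[3,5‑bis(methoxymethoxy)phenyl]‑3‑hydroxypropanoate
Conditions: Cs2CO3 (1.1 equiv), DMSO, 25–40 °C
Reagents that add atoms: none
Why: SNAr at the fluoride para to CHO by the more acidic α‑hydroxyl of the α‑hydroxy ester (the hydroxyl that is selectively sulfonylated in syn‑2,3‑dihydroxy esters), which puts the C2 oxygen para to the formyl group; C3 is untouched and C2 may epimerise without consequence because it is planarised in step 8.

**Step 7**
Reactants: 10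
Product: 11, (2S,3R)‑3‑[3,5‑bis(methoxymethoxy)phenyl]‑6‑formyl‑2,3‑dihydro‑1,4‑benzodioxine‑2‑carboxylic acid (trans)
Conditions: Pd(OAc)2 (3 mol%), t‑BuXPhos (6 mol%), K3PO4, toluene, 70 °C; then LiOH, THF/H2O, 0 °C (one pot); citric acid work‑up
Reagents that add atoms: lithium hydroxide (hydroxide O), [Li+].[OH-]
Why: Pd‑catalysed intramolecular C–O coupling (Buchwald‑type etherification) of the benzylic alcohol with the ortho C–Br closes the 1,4‑dioxane ring with retention at C3 (no bond to C3 is broken) and places the C3 oxygen meta to CHO; cold saponification then frees the acid before enolate‑mediated ring opening can occur.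

**Step 8**
Reactants: 11; 4 (2 equiv)
Product: 12, (2R,3R)‑2‑[3,4‑bis(methoxymethoxy)phenyl]‑3‑[3,5‑bis(methoxymethoxy)phenyl]‑2,3‑dihydro‑1,4‑benzodioxine‑6‑carbaldehyde (trans)
Conditions: 4CzIPN (2 mol%), NiBr2·glyme (10 mol%), dtbbpy (12 mol%), Cs2CO3 (1.2 equiv), DMF (0.05 M), 450 nm LEDs, 25 °C, degassed
Reagents that add atoms: none
Why: Proposed new method: diastereoconvergent Ni/photoredox decarboxylative arylation of a 3‑aryl‑2,3‑dihydro‑1,4‑benzodioxine‑2‑carboxylic acid — excited 4CzIPN oxidises the caesium carboxylate, loss of CO2 gives a planarised C2 α‑aryloxy radical (so any C2 epimer of 11 converges), (dtbbpy)Ni(Ar)Br traps it and C–C reductive elimination from Ni(III) occurs anti to the pseudo‑equatorial C3 aryl group, so the (2R) centre is formed trans to, and controlled by, the tartrate‑derived C3 with an achiral catalyst; capture by Ni is expected to outrun β‑scission of the C3–O4 bond; the closest known reaction type is metallaphotoredox decarboxylative arylation of simple cyclic α‑oxy acids, which has not been shown on 3‑substituted benzodioxane acids or used for 1,2‑induction in this ring.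

**Step 9**
Reactants: 12
Product: 13, (2R,3R)‑2‑[3,4‑bis(methoxymethoxy)phenyl]‑3‑[3,5‑bis(methoxymethoxy)phenyl]‑6‑ethenyl‑2,3‑dihydro‑1,4‑benzodioxine
Conditions: Ph3PCH3Br, KOt‑Bu, THF, 0 °C → rt
Reagents that add atoms: methyltriphenylphosphonium bromide (CH2), C[P+](c1ccccc1)(c1ccccc1)c1ccccc1.[Br-]
Why: Wittig methylenation of the aryl aldehyde; the benzodioxane C–H bonds are not acidic, so both stereocentres are unaffected.

**Step 10**
Reactants: 13; 2
Product: 14, (2R,3R)‑2‑[3,4‑bis(methoxymethoxy)phenyl]‑3‑[3,5‑bis(methoxymethoxy)phenyl]‑6‑{(E)‑2‑[3,5‑bis(methoxymethoxy)phenyl]ethenyl}‑2,3‑dihydro‑1,4‑benzodioxine (hexa‑O‑MOM‑maackin)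
Conditions: Pd(OAc)2 (5 mol%), P(o‑tol)3 (10 mol%), Et3N, DMF, 100 °C, dark
Reagents that add atoms: none
Why: Mizoroki–Heck arylation of the styrene gives the E‑stilbene (syn insertion, syn β‑hydride elimination); it is run after both photochemical steps so the stilbene is never exposed to a triplet sensitiser.

**Step 11**
Reactants: 14
Product: 15, Maackin, 5‑[(E)‑2‑[(2R,3R)‑2‑(3,4‑dihydroxyphenyl)‑3‑(3,5‑dihydroxyphenyl)‑2,3‑dihydro‑1,4‑benzodioxin‑6‑yl]ethenyl]benzene‑1,3‑diol
Conditions: 3 M HCl, MeOH/THF, 45 °C, argon, dark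
Reagents that add atoms: none
Why: Acid cleavage of the six MOM acetals (no benzodioxane C–O bond is an acetal); under the same conditions any cis epimer at the now p‑hydroxybenzylic C2 equilibrates to the more stable trans isomer, while the non‑ionisable C3 holds the absolute configuration.

## Compound list

1 | 5‑bromobenzene‑1,3‑diol | Oc1cc(O)cc(Br)c1 | starting material
2 | 1‑bromo‑3,5‑bis(methoxymethoxy)benzene | COCOc1cc(Br)cc(OCOC)c1 | intermediate
3 | 4‑bromobenzene‑1,2‑diol | Oc1ccc(Br)cc1O | starting material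
4 | 4‑bromo‑1,2‑bis(methoxymethoxy)benzene | COCOc1ccc(Br)cc1OCOC | intermediate
5 | dimethyl (4S,5S)‑2,2‑dimethyl‑1,3‑dioxolane‑4,5‑dicarboxylate | COC(=O)[C@H]1OC(C)(C)O[C@@H]1C(=O)OC | starting material
6 | (4S,5S)‑5‑(methoxycarbonyl)‑2,2‑dimethyl‑1,3‑dioxolane‑4‑carboxylic acid | COC(=O)[C@H]1OC(C)(C)O[C@@H]1C(=O)O | intermediate
7 | methyl (4S,5R)‑5‑[3,5‑bis(methoxymethoxy)phenyl]‑2,2‑dimethyl‑1,3‑dioxolane‑4‑carboxylate | COC(=O)[C@H]1OC(C)(C)O[C@@H]1c1cc(OCOC)cc(OCOC)c1 | intermediate
8 | methyl (2S,3R)‑3‑[3,5‑bis(methoxymethoxy)phenyl]‑2,3‑dihydroxypropanoate | COC(=O)[C@@H](O)[C@H](O)c1cc(OCOC)cc(OCOC)c1 | intermediate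
9 | 3‑bromo‑4‑fluorobenzaldehyde | O=Cc1ccc(F)c(Br)c1 | starting material
10 | methyl (2S,3R)‑2‑(2‑bromo‑4‑formylphenoxy)‑3‑[3,5‑bis(methoxymethoxy)phenyl]‑3‑hydroxypropanoate | COC(=O)[C@@H](Oc1ccc(C=O)cc1Br)[C@H](O)c1cc(OCOC)cc(OCOC)c1 | intermediate
11 | (2S,3R)‑3‑[3,5‑bis(methoxymethoxy)phenyl]‑6‑formyl‑2,3‑dihydro‑1,4‑benzodioxine‑2‑carboxylic acid | OC(=O)[C@H]1Oc2ccc(C=O)cc2O[C@@H]1c1cc(OCOC)cc(OCOC)c1 | intermediate
12 | (2R,3R)‑2‑[3,4‑bis(methoxymethoxy)phenyl]‑3‑[3,5‑bis(methoxymethoxy)phenyl]‑2,3‑dihydro‑1,4‑benzodioxine‑6‑carbaldehyde | COCOc1ccc(cc1OCOC)[C@H]1Oc2ccc(C=O)cc2O[C@@H]1c1cc(OCOC)cc(OCOC)c1 | intermediate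
13 | (2R,3R)‑2‑[3,4‑bis(methoxymethoxy)phenyl]‑3‑[3,5‑bis(methoxymethoxy)phenyl]‑6‑ethenyl‑2,3‑dihydro‑1,4‑benzodioxine | COCOc1ccc(cc1OCOC)[C@H]1Oc2ccc(C=C)cc2O[C@@H]1c1cc(OCOC)cc(OCOC)c1 | intermediate
14 | hexa‑O‑MOM‑maackin (name as in step 10) | COCOc1ccc(cc1OCOC)[C@H]1Oc2ccc(/C=C/c3cc(OCOC)cc(OCOC)c3)cc2O[C@@H]1c1cc(OCOC)cc(OCOC)c1 | intermediate
15 | Maackin | Oc1cc(O)cc(/C=C/c2ccc3c(c2)O[C@H](c2cc(O)cc(O)c2)[C@@H](c2ccc(O)c(O)c2)O3)c1 | target

## Step count and risks

Total steps: 11. Longest linear sequence: 9 (5 → 6 → 7 → 8 → 10 → 11 → 12 → 13 → 14 → 15; steps 3–11).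

Three steps most likely to fail:

1. **Step 8 (proposed new step).** Risks are a poor trans:cis ratio, β‑scission or protodecarboxylation of the benzodioxanyl radical, and slow oxidative addition of the electron‑rich bromide 4. Fallback (known chemistry): convert 11 into its N‑hydroxyphthalimide ester and use the thermal Ni‑catalysed decarboxylative Negishi arylation with the arylzinc made from 4. This is reductive activation with an aryl nucleophile and no light; any cis product is still corrected in step 11.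

2. **Step 6 (α‑selective SNAr).** Risks are competing O‑arylation of the benzylic OH and base‑induced retro‑aldol of the β‑hydroxy ester. Fallback: convert diol 8 into its cyclic sulfate (SOCl2, then RuCl3/NaIO4) and open it at C2 with the phenoxide of 3‑bromo‑4‑hydroxybenzaldehyde, then hydrolyse the sulfate monoester. Cyclic sulfates of 2,3‑dihydroxy esters open at C2; the inversion at C2 does not matter and the C3–O bond is untouched.

3. **Step 7 (Pd C–O ring closure).** Risks are β‑hydride elimination of the secondary benzylic alkoxide and base‑mediated ring opening of the α‑aryloxy ester. Fallback: reverse the order of Ar–O bond formation and avoid metal catalysis. Use 4‑fluoro‑3‑hydroxybenzaldehyde, etherify the benzylic OH by Mitsunobu reaction (inversion, so start from the L‑tartrate‑derived enantiomer of 8), and close the ring by intramolecular SNAr of the α‑alkoxide onto the fluoride para to CHO.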